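**Assumption:** the target is the natural normal-series drimane (10β-Me, 5α-H, 9α-H, 4β-Me, 4α-CH2OH). Geranylacetone, gentisaldehyde and the simple reagents are commercial.

## Retrosynthetic overview
1. Epoxypholamin A comes from global desilylation of an epoxy-enone. That is made by ketal hydrolysis, Luche reduction, Weitz–Scheffer epoxidation and PIDA/MeOH dearomatisation of a 2-alkyl-4-methoxyphenol. The cyclohexenone ring is therefore formed last, from an arene.
2. The drimane–arene comes from one Ti(III) radical cascade of an (E,E)-epoxyfarnesyl arene, which forms rings A and B. The Sharpless epoxide carries a C(Me)(CH2OTBS) terminus that becomes C4. Its CH–O carbon sets the absolute sense, and C3 is then deoxygenated.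
3. The polyene is built from geranylacetone by terminal SeO2 oxidation, Sharpless epoxidation, TBS protection, HWE, DIBAL reduction and Appel bromination. It is coupled by a cuprate to the aryl bromide made from gentisaldehyde.
4. Ring order: A and B (radical cascade), then the arene, then the cyclohexenone epoxide (dearomatisation, epoxidation, reduction, ketal cleavage).

## Route

**Step 1**
Reactants: 1 (E)-geranylacetone
Product: 2 (5E,9E)-11-hydroxy-6,10-dimethylundeca-5,9-dien-2-one
Conditions: SeO2 (10 mol%), tBuOOH, salicylic acid (cat.), CH2Cl2, 0 °C → rt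
Reagents that add atoms: tBuOOH (CC(C)(C)OO)
Why: Umbreit–Sharpless catalytic SeO2/tBuOOH allylic oxidation hydroxylates the terminal trisubstituted alkene at the (E)-methyl, giving the (E)-allylic alcohol needed for Sharpless epoxidation and later for C18 (moderate yield, some over-oxidation).

**Step 2**
Reactants: 2
Product: 3 (5E)-8-[(2S,3S)-3-(hydroxymethyl)-3-methyloxiran-2-yl]-6-methyloct-5-en-2-one
Conditions: Ti(OiPr)4, L-(+)-DET, tBuOOH, 4 Å MS, CH2Cl2, −25 °C
Reagents that add atoms: tBuOOH (CC(C)(C)OO)
Why: Sharpless asymmetric epoxidation acts only on the free allylic alcohol, and L-(+)-DET gives the (2S,3S) epoxide, whose CH–O carbon (S, as in (3S)-2,3-oxidosqualene) is the future C3 and fixes the normal-series absolute configuration (the configuration of the quaternary epoxide carbon is erased later by radical opening).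

**Step 3**
Reactants: 3
Product: 4 (5E)-8-[(2S,3S)-3-(TBSO-methyl)-3-methyloxiran-2-yl]-6-methyloct-5-en-2-one
Conditions: TBSCl, imidazole, DMF, rt
Reagents that add atoms: TBSCl (CC(C)(C)[Si](C)(C)Cl)
Why: Silyl protection of the primary alcohol, which becomes C18-OTBS, through the HWE, hydride and radical steps.

**Step 4**
Reactants: 4
Product: 5 ethyl (2E,6E)-9-[(2S,3S)-3-(TBSO-methyl)-3-methyloxiran-2-yl]-3,7-dimethylnona-2,6-dienoate
Conditions: (EtO)2P(O)CH2CO2Et, NaH, THF, 0 °C → rt; chromatographic removal of the Z isomer (E/Z about 4:1)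
Reagents that add atoms: triethyl phosphonoacetate (CCOC(=O)CP(=O)(OCC)OCC)
Why: Horner–Wadsworth–Emmons olefination converts the methyl ketone into the E-trisubstituted enoate of the farnesoate pattern, and the epoxide and TBS ether tolerate NaH at 0 °C.

**Step 5**
Reactants: 5
Product: 6 (2E,6E)-9-[(2S,3S)-3-(TBSO-methyl)-3-methyloxiran-2-yl]-3,7-dimethylnona-2,6-dien-1-ol
Conditions: DIBAL-H (2.5 equiv), CH2Cl2, −78 °C
Reagents that add atoms: none
Why: DIBAL-H reduces the conjugated ester to the allylic alcohol at low temperature while the epoxide and TBS ether are untouched.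

**Step 6**
Reactants: 6
Product: 7 (2S,3S)-2-[(3E,7E)-9-bromo-3,7-dimethylnona-3,7-dien-1-yl]-3-(TBSO-methyl)-3-methyloxirane (epoxyfarnesyl bromide)
Conditions: CBr4, PPh3, CH2Cl2, 0 °C
Reagents that add atoms: CBr4 (BrC(Br)(Br)Br)
Why: Appel bromination proceeds under neutral conditions without allylic transposition, so the E-alkenes and the epoxide survive.

**Step 7**
Reactants: 8 gentisaldehyde (2,5-dihydroxybenzaldehyde)
Product: 9 2-hydroxy-5-(methoxymethoxy)benzaldehyde
Conditions: MOMCl (1.05 equiv), iPr2NEt, CH2Cl2, 0 °C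
Reagents that add atoms: MOMCl (ClCOC)
Why: The 2-OH is hydrogen-bonded to the aldehyde, so acetal formation occurs chemoselectively at the free 5-OH.

**Step 8**
Reactants: 9
Product: 10 2-methoxy-5-(methoxymethoxy)benzaldehyde
Conditions: MeI, K2CO3, DMF, rt
Reagents that add atoms: MeI (CI)
Why: O-Methylation of the remaining phenol; this OMe carbon becomes the ketal carbon of the quinone monoketal.

**Step 9**
Reactants: 10
Product: 11 4-bromo-2-methoxy-5-(methoxymethoxy)benzaldehyde
Conditions: NBS, MeCN, 0 °C → rt
Reagents that add atoms: NBS (O=C1CCC(=O)N1Br)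
Why: Electrophilic bromination goes ortho to the 5-OMOM group and para to the CHO, by analogy with 2,5-dimethoxybenzaldehyde (which brominates at C4), and NBS avoids HBr that would cleave the MOM group.

**Step 10**
Reactants: 11
Product: 12 [4-bromo-2-methoxy-5-(methoxymethoxy)phenyl]methanol
Conditions: NaBH4, MeOH, 0 °C
Reagents that add atoms: none
Why: Simple hydride reduction of the aryl aldehyde.

**Step 11**
Reactants: 12
Product: 13 tert-butyl{[4-bromo-2-methoxy-5-(methoxymethoxy)benzyl]oxy}dimethylsilane
Conditions: TBSCl, imidazole, DMF, rt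
Reagents that add atoms: TBSCl (CC(C)(C)[Si](C)(C)Cl)
Why: Silyl protection of the future hydroxymethyl group on the enone double bond of the target ring.

**Step 12**
Reactants: 13; 7
Product: 14 (2S,3S)-epoxyfarnesyl arene: 2-[(3E,7E)-9-aryl-3,7-dimethylnona-3,7-dien-1-yl]-3-(TBSO-methyl)-3-methyloxirane, aryl = 2-methoxy-4-(TBSO-methyl)... i.e. 5-(MOMO)-4-alkyl-2-methoxybenzyl TBS ether
Conditions: 13, t-BuLi (2 equiv), THF, −78 °C; then CuBr·SMe2; then 7, −78 → −20 °C
Reagents that add atoms: none
Why: Li–Br exchange (directed by the ortho OMOM) gives the aryl copper, which undergoes SN2 (α) allylic substitution with the farnesyl bromide (organocuprate allylic coupling), keeping both E-alkenes and the trisubstituted epoxide.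

**Step 13**
Reactants: 14
Product: 15 trans-decalin 3β-alcohol: 5α-H, 10β-Me, 9α-H, 9β-CH2Ar, 4β-Me/4α-CH2OTBS, exocyclic C8=CH2
Conditions: Cp2TiCl2 (2.2 equiv), Zn, 2,4,6-collidine, THF, rt
Reagents that add atoms: none
Why: Proposed new method: Nugent–RajanBabu Ti(III) homolytic opening of the trisubstituted epoxide gives the planar C4 tertiary radical, which undergoes two chair-like 6-endo cyclisations (C4–C5, then C10–C9) to the trans-decalin, and the C8 radical is trapped by Cp2TiCl and undergoes β-H elimination to the exocyclic alkene; the closest known reaction is the Cuerva–Oltra/Barrero Ti(III) cyclisation of epoxyfarnesyl acetates and epoxyfarnesyl arenes to 3β-hydroxydrimanes, extended here to a C4 CH2OTBS terminus, where the larger CH2OTBS is expected to sit equatorial (4α) in the chair transition state and the minor C4 epimer is removed chromatographically.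

**Step 14**
Reactants: 15
Product: 16 3β-O-(S-methyl xanthate) of 15
Conditions: NaH, imidazole (cat.), THF; then CS2; then MeI
Reagents that add atoms: CS2 (S=C=S); MeI (CI)
Why: Xanthate formation activates the hindered 3β-OH for Barton–McCombie deoxygenation, because C3 is a CH2 in the target.

**Step 15**
Reactants: 16
Product: 17 3-deoxy drim-8(12)-ene, 4α-CH2OTBS, C11-aryl (MOM)
Conditions: Bu3SnH, AIBN, PhMe, 110 °C
Reagents that add atoms: none
Why: Barton–McCombie radical deoxygenation removes the C3 oxygen, and no stereocentre is left at C3, so C4, C5 and C10 are unaffected.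

**Step 16**
Reactants: 17
Product: 18 drim-7-ene (endocyclic C7=C8), 4α-CH2OTBS, C11-aryl (MOM)
Conditions: Co(salen)Cl (5 mol%), PhSiH3 (10 mol%), PhH, rt
Reagents that add atoms: none
Why: Shenvi-type Co–H hydrogen-atom-transfer isomerisation adds H to the exocyclic CH2 and Co then removes H from the less hindered C7 rather than the tertiary C9, converting the 1,1-disubstituted alkene into the trisubstituted Δ7 alkene without touching the C9 stereocentre.

**Step 17**
Reactants: 18
Product: 19 phenol (2-alkyl-4-methoxyphenol core; both primary OTBS groups intact)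
Conditions: TMSOTf, 2,2′-bipyridyl, MeCN, 0 °C → rt; then H2O
Reagents that add atoms: none
Why: Fujioka TMSOTf/2,2′-bipyridyl converts the aryl MOM ether to a pyridinium intermediate that gives the free phenol on aqueous work-up, under buffered conditions that leave the primary TBS ethers and the trisubstituted alkene intact.

**Step 18**
Reactants: 19
Product: 20 quinone monoketal: 2-alkyl-4,4-dimethoxy-5-(TBSO-methyl)cyclohexa-2,5-dien-1-one
Conditions: PhI(OAc)2, MeOH, 0 °C
Reagents that add atoms: MeOH (CO)
Why: Kita/Swenton oxidative dearomatisation of the 4-methoxyphenol places the carbonyl at the phenol carbon (next to the alkyl-bearing carbon) and the dimethyl ketal at the para OMe carbon (next to the CH2OTBS carbon), which differentiates the two oxygens for the later steps.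

**Step 19**
Reactants: 20
Product: 21 epoxy-dienone ketal (epoxide on the alkyl-bearing C=C)
Conditions: 30% H2O2, NaOH (cat.), MeOH/THF, 0 °C
Reagents that add atoms: H2O2 (OO)
Why: Weitz–Scheffer nucleophilic epoxidation occurs at the unsubstituted β-carbon of the α-alkyl enone (the other enone β-carbon is fully substituted and next to the ketal), and because the faces are differentiated only by the remote drimane, the diastereomer with the target configuration is separated by HPLC.

**Step 20**
Reactants: 21
Product: 22 epoxy allylic alcohol ketal, C-OH trans to the epoxide oxygen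
Conditions: NaBH4, CeCl3·7H2O, MeOH, −78 °C
Reagents that add atoms: none
Why: In the Luche 1,2-reduction, hydride enters from the epoxide-oxygen face, anti to the bulky drimanylmethyl group on the adjacent quaternary carbon, so the new OH is trans to the epoxide O, as in the target.

**Step 21**
Reactants: 22
Product: 23 epoxy-enone bis-TBS ether (ketone unmasked)
Conditions: PPTS (0.3 equiv), acetone/H2O (9:1), 50 °C
Reagents that add atoms: H2O (O)
Why: Mildly acidic ketal hydrolysis unmasks the C2 carbonyl as the conjugated enone (sluggish next to the epoxide, and any TBS loss is tolerated because the next step removes the rest).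

**Step 22**
Reactants: 23
Product: 24 Epoxypholamin A
Conditions: HF·pyridine, THF/pyridine, 0 °C → rt
Reagents that add atoms: none
Why: Buffered fluoride cleaves both primary TBS ethers under conditions mild enough to spare the epoxide, the allylic alcohol and the enone.

## Compound list
1 | (E)-geranylacetone | CC(=O)CC/C=C(C)/CCC=C(C)C | starting material
2 | (5E,9E)-11-hydroxy-6,10-dimethylundeca-5,9-dien-2-one | CC(=O)CC/C=C(C)/CC/C=C(\C)CO | intermediate
3 | (5E)-8-[(2S,3S)-3-(hydroxymethyl)-3-methyloxiran-2-yl]-6-methyloct-5-en-2-one | CC(=O)CC/C=C(C)/CC[C@@H]1O[C@@]1(C)CO | intermediate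
4 | TBS ether of 3 | CC(=O)CC/C=C(C)/CC[C@@H]1O[C@@]1(C)CO[Si](C)(C)C(C)(C)C | intermediate
5 | ethyl (2E,6E)-9-[(2S,3S)-3-(TBSO-methyl)-3-methyloxiran-2-yl]-3,7-dimethylnona-2,6-dienoate | CCOC(=O)/C=C(\C)CC/C=C(C)/CC[C@@H]1O[C@@]1(C)CO[Si](C)(C)C(C)(C)C | intermediate
6 | (2E,6E)-epoxyfarnesol TBS ether (dienol) | OC/C=C(\C)CC/C=C(C)/CC[C@@H]1O[C@@]1(C)CO[Si](C)(C)C(C)(C)C | intermediate
7 | (2E,6E)-epoxyfarnesyl bromide, TBS ether | BrC/C=C(\C)CC/C=C(C)/CC[C@@H]1O[C@@]1(C)CO[Si](C)(C)C(C)(C)C | intermediate
8 | 2,5-dihydroxybenzaldehyde (gentisaldehyde) | O=Cc1cc(O)ccc1O | starting material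
9 | 2-hydroxy-5-(methoxymethoxy)benzaldehyde | O=Cc1cc(OCOC)ccc1O | intermediate
10 | 2-methoxy-5-(methoxymethoxy)benzaldehyde | O=Cc1cc(OCOC)ccc1OC | intermediate
11 | 4-bromo-2-methoxy-5-(methoxymethoxy)benzaldehyde | O=Cc1cc(OCOC)c(Br)cc1OC | intermediate
12 | [4-bromo-2-methoxy-5-(methoxymethoxy)phenyl]methanol | OCc1cc(OCOC)c(Br)cc1OC | intermediate
13 | aryl bromide, benzylic TBS ether | COCOc1cc(CO[Si](C)(C)C(C)(C)C)c(OC)cc1Br | intermediate
14 | epoxyfarnesyl arene (E,E; 2S,3S-epoxide) | C[C@@]1(CO[Si](C)(C)C(C)(C)C)O[C@H]1CC/C(C)=C/CC/C(C)=C/Cc1cc(OC)c(CO[Si](C)(C)C(C)(C)C)cc1OCOC | intermediate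
15 | bicyclic 3β-alcohol, exocyclic alkene | C=C1CC[C@H]2[C@](C)(CO[Si](C)(C)C(C)(C)C)[C@@H](O)CC[C@]2(C)[C@H]1Cc1cc(OC)c(CO[Si](C)(C)C(C)(C)C)cc1OCOC | intermediate
16 | 3β-O-(S-methyl xanthate) of 15 | C=C1CC[C@H]2[C@](C)(CO[Si](C)(C)C(C)(C)C)[C@@H](OC(=S)SC)CC[C@]2(C)[C@H]1Cc1cc(OC)c(CO[Si](C)(C)C(C)(C)C)cc1OCOC | intermediate
17 | 3-deoxy exocyclic alkene | C=C1CC[C@H]2[C@](C)(CO[Si](C)(C)C(C)(C)C)CCC[C@]2(C)[C@H]1Cc1cc(OC)c(CO[Si](C)(C)C(C)(C)C)cc1OCOC | intermediate
18 | drim-7-ene, aryl MOM ether | CC1=CC[C@H]2[C@](C)(CO[Si](C)(C)C(C)(C)C)CCC[C@]2(C)[C@H]1Cc1cc(OC)c(CO[Si](C)(C)C(C)(C)C)cc1OCOC | intermediate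
19 | phenol | CC1=CC[C@H]2[C@](C)(CO[Si](C)(C)C(C)(C)C)CCC[C@]2(C)[C@H]1Cc1cc(OC)c(CO[Si](C)(C)C(C)(C)C)cc1O | intermediate
20 | quinone monoketal | CC1=CC[C@H]2[C@](C)(CO[Si](C)(C)C(C)(C)C)CCC[C@]2(C)[C@H]1CC3=CC(OC)(OC)C(CO[Si](C)(C)C(C)(C)C)=CC3=O | intermediate
21 | epoxy-dienone ketal | CC1=CC[C@H]2[C@](C)(CO[Si](C)(C)C(C)(C)C)CCC[C@]2(C)[C@H]1C[C@@]34O[C@@H]3C(OC)(OC)C(CO[Si](C)(C)C(C)(C)C)=CC4=O | intermediate
22 | epoxy allylic alcohol ketal | CC1=CC[C@H]2[C@](C)(CO[Si](C)(C)C(C)(C)C)CCC[C@]2(C)[C@H]1C[C@@]34O[C@@H]3C(OC)(OC)C(CO[Si](C)(C)C(C)(C)C)=C[C@H]4O | intermediate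
23 | epoxy-enone bis-TBS ether | CC1=CC[C@H]2[C@](C)(CO[Si](C)(C)C(C)(C)C)CCC[C@]2(C)[C@H]1C[C@@]34O[C@@H]3C(=O)C(CO[Si](C)(C)C(C)(C)C)=C[C@H]4O | intermediate
24 | Epoxypholamin A | CC1=CC[C@H]2[C@](C)(CO)CCC[C@]2(C)[C@H]1C[C@@]34O[C@@H]3C(=O)C(CO)=C[C@H]4O | target

## Totals
Total steps: 22 (17 on the polyene/drimane branch, 5 on the arene branch). Longest linear sequence: 17 steps, from geranylacetone (steps 1–6 and 12–22).

**Three steps most likely to fail**
1. **Step 13 (Ti(III) bicyclisation).** Yield, the C4 epimer ratio (the planar radical erases the epoxide's quaternary-carbon configuration) and the exocyclic/endocyclic alkene ratio are all at risk.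
   - Fallback: switch to a Wieland–Miescher-ketone route. Li/NH3 reductive methylation, then enolate hydroxymethylation with α-face attack, fixes 4β-Me/4α-CH2OR, and ring B is built from the C9 ketone.
2. **Step 19 (quinone monoketal epoxidation).** The facial selectivity set only by the remote drimane may be poor.
   - Fallback: replace substrate control with catalyst control, using a Cinchona-derived phase-transfer epoxidation (Lygo-type, NaOCl) on 20, and separate the diastereomers by HPLC.
3. **Step 21 (ketal hydrolysis next to the epoxide and allylic alcohol).** The hydrolysis may be too slow, or acid may open the epoxide.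
   - Fallback: drop the ketal-differentiation strategy for this stage. Hydrolyse the ketal of 21 to the epoxy-quinone, reduce both carbonyls (NaBH4/CeCl3) to the diol, then selectively oxidise the less hindered allylic carbinol next to the epoxide CH with MnO2 before the HF·pyridine step.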